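Readings and results stem from a simulated flask on assumed constants, noise included.

- Target and trapped intermediate add up to 99.9% at the end of the summer run and 99.7% in the spring run, so we reckon the small one, the trapped share, and let target take the rest.

| flask | substrate | reagent | capture agent | free catalyst | second catalyst | remark | time |
|---|---|---|---|---|---|---|---|
| summer | 0.015 M (in portions, 4) | 1.5 equiv | 0.031 M | 2.5 mol% | 0.78 mol% | run made earlier; portions every 30 s |  |
| dawn | 0.062 M (in portions, 4) | 1.5 equiv | 0.031 M | 2.5 mol% | 0.78 mol% | run made earlier; portions every 30 s |  |
| spring | 0.031 M (in portions, 4) | 2.2 equiv | 0.031 M | 2.5 mol% | 0.78 mol% | run made earlier; portions every 30 s |  |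
| flask | 0.031 M (in portions, 4) | 1.50 equiv | 0.0310 M | 2.5 mol% | 0.78 mol% | the portions of substrate follow each other after 30 s, the first at the start | 4.0 h |

- summer (time / h: target / %, trapped intermediate / %): 0.200: 51.3, 6.3; 0.333: 69.0, 10.5; 0.667: 84.8, 12.7; 1.33: 86.5, 13.7; 2.50: 86.6, 13.3
- dawn (time / h: target / %, trapped intermediate / %): 0.500: 100.1, 1.1; 1.00: 99.0, 1.0; 1.33: 98.3, 1.6; 2.00: 99.9, 2.2; 2.50: 98.0, 1.5
- spring (time / h: target / %, trapped intermediate / %): 0.200: 90.3, 1.7; 0.333: 96.8, 2.3; 0.667: 97.9, 1.4; 1.33: 98.0, 2.2; 2.50: 97.7, 2.0

(readings scatter by 0.5 percentage points)

- amount of target at 4.0 h, in percent of the substrate charged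
- amount of trapped intermediate at 4.0 h, in percent of the substrate charged

- Target in the summer run reads 86.5% at 1.33 h and 86.6% at 2.50 h, and the asked 4.0 h is later, so we reckon the final split.
- We assume one reagent per target, so the mean reagent while target forms is its charge less half the substrate. The second catalyst is charged in mol%, so it follows [substrate].
- Our trap constant is the ratio of trapped to target, the inverse of a selectivity factor, times [substrate] times [mean reagent]. The last readings of the summer run, with the largest final trapped reading, give 3.46 × 10⁻⁵ M^2, and those of the spring run, with more equivalents of reagent, give 3.34 × 10⁻⁵ M^2.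
- Trapped would equal target if [substrate] times [mean reagent] fell to the trap constant. In this flask the trap constant divided by that product is 0.0360, so the product is 27.8 times the trap constant, and we expect 3.47% trapped.
- The forecast, reasoning that “Capture competes with onward conversion of the intermediate”, says 96% target and 4% trapped, a little more trapped than our figure.

    open intermediate + capture agent → trapped intermediate (k = 0.0186 M⁻¹ s⁻¹)
    reagent + second catalyst + open intermediate → second catalyst + target (k = 2000 M⁻² s⁻¹)
    substrate + free catalyst → free catalyst + open intermediate (k = 5.28 M⁻¹ s⁻¹)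

- The flask gives 96.1% target and 3.86% trapped intermediate. At 0.0602 h in this flask, open intermediate was going to target 30 times as fast as into the trap. With the recipe at 0.012 M of substrate, the trap constant gives a ratio of 0.240, or 19.4% trapped, and that flask holds 19.1%.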